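## Structural features

The target (28, C25H42O) is a linearly fused 5-8-6-5 tetracycle: cyclopentane ring A, cyclooctene ring B, cyclohexane ring C and cyclopentane ring D, with trans B/C and trans C/D fusions. All functionality sits in ring B: a tetrasubstituted alkene joins the methyl-bearing ring B carbon to the A/B fusion carbon (exocyclic to ring A), and the neighbouring B/C fusion carbon carries a tertiary, hence allylic, alcohol. The eight stereocentres form three clusters:

- ring A: CH(CH3) next to the A/B fusion CH;
- ring B: CH(CH3), the adjacent B/C fusion CH and the carbinol carbon;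
- rings C/D: the quaternary methyl carbon, the C/D fusion CH and the isopropyl-bearing CH, with methyl, ring C bond and isopropyl all on one face of ring D.

The tertiary allylic alcohol is the fragile group (ionisation, dehydration or allylic transposition under acid), and the tetrasubstituted alkene can migrate under acid. The real difficulty is the eight-membered ring with its trans fusion to ring C, and the relay of configuration from the C/D unit to the two remote ring A centres through rings that carry no functional group. The feature used here is that the methyl-bearing alkene carbon of ring B is a masked ketone carbon. Its two neighbours on the ring A side, the ring A alkene carbon and the A/B fusion CH, are then the α- and β-carbons of a ring B enone, so ring A can be annulated as a three-carbon unit across that enone.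

## Logic of the disconnections

**28 ⇒ 27 ⇒ 26 ⇒ 24.** The bond cut is the one between the ring B alkene carbon and its methyl group, after the alcohol has been masked as a silyl ether. The tetrasubstituted alkene next to the tertiary alcohol is the most sensitive part and is therefore made last, from a ketone via its alkenyl triflate. Ketone 24 has a single α-hydrogen, on ring A, so regiochemistry and alkene geometry are fixed by the ring system. The forward steps must enolise a hindered ketone and couple a methyl nucleophile at a fully substituted alkenyl triflate.

**24 ⇒ 23 ⇒ 22.** No skeletal bond is cut; the ring A alkene and the silicon substituent are put back. Both are the footprint of the annulation. The forward steps must remove silicon without moving the alkene towards the CH(CH3) carbon, then saturate a disubstituted cyclopentene.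

**22 ⇒ 17 + 21.** Two ring A bonds are cut: A/B fusion CH to CH(CH3), and ketone α-carbon to the ring A alkene CH. This removes ring A and both of its stereocentres in one operation and leaves tricyclic enone 17 and the three-carbon partner 21. The forward step must add to the enone face away from the silyl ether, and ring closure must outrun loss of silicon. The methyl centre is put under reagent control by using 21 as a single enantiomer.

**17 ⇒ 16.** The enone C=C of ring B is cut (ring-closing metathesis). An eight-membered ring can only hold the cis alkene, and the two chains sit on adjacent equatorial positions of the ring C chair. The forward step needs high dilution and a catalyst that accepts a hindered vinyl ketone.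

**16 ⇒ 15 ⇒ 13.** The bond between the carbinol carbon and the acyl carbon is cut. This returns ketone 13 and a three-carbon acryloyl anion equivalent. The nucleophile must enter equatorially, trans to the α side chain, to give the axial alcohol.

**13 ⇒ 12 ⇒ 10.** The sp3–sp2 bond between the homoallylic CH2 and the terminal vinyl group is cut. This shortens the side chain to the but-3-en-2-yl group that a sigmatropic shift can deliver. The forward step is an anti-Markovnikov hydroboration and alkyl–vinyl coupling; the ketone is reduced in passing and re-oxidised.

**10 ⇒ 7.** The bond between the ring C α-carbon and the side-chain CH(CH3) is cut. The two adjacent centres are linked through a chair [3,3] transition state, so the side-chain centre follows from the alkene geometry of the crotyl unit and from the face of the ring that is attacked. The forward step relies on enolisation away from the ring fusion and on attack anti to the axial angular methyl.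

**7 ⇒ 6 ⇒ 4 ⇒ 2 ⇒ 1.** The C–isopropyl bond is cut and the ring D oxygen of 1 is restored. The cyclopentanone carbonyl of 1 is on the wrong carbon for the isopropyl group, but it allows dehydrogenation of the adjacent CH2–CH2 unit, which makes the carbon next to the ring fusion electrophilic. The same carbonyl is then deleted through the enolate formed in the addition. The demand is that the final reduction of 6 delivers hydrogen anti to the angular methyl at both new centres.

**21 ⇒ 18.** The allene is traced to a propargylic alcohol; C–O is replaced by C–H with 1,3-transposition, converting a stereocentre into the axis.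

## Other disconnections considered

Alternative 1: Pauson–Khand annulation of rings C and D. The cut removes the C/D fusion bond and the two bonds to the ring D carbonyl. Enyne A1 (rings A and B complete, a methallyl group on the B/C fusion CH and a 4-methylpent-2-ynyl group on the carbinol carbon) would be treated with Co2(CO)8 to give cyclopentenone A2.

- In favour: three C–C bonds, two rings and the quaternary carbon are made in one step. On skeletal bonds per step this plan is better than the chosen one.
- Against: 1,7-enynes with a 1,1-disubstituted alkene are slow substrates. The quaternary centre would depend on 1,3-induction from ring B. The tetrasubstituted enone would then have to be reduced to a trans-hydrindane with the isopropyl group cis to the methyl, and the ring D ketone removed, all in the presence of the acid-sensitive allylic alcohol.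
- Comparison: the chosen plan buys the quaternary centre in 1, sets the C/D centres on a small bicycle and leaves only two centres for the late ring-forming step.

Alternative 2: transannular carbonyl-ene closure. The cut is the B/C fusion bond. Twelve-membered enone A3 (rings A and D attached to a macrocycle with an (E)-trisubstituted alkene) would be treated with Me2AlCl to give alcohol A4, whose exocyclic methylene must then be hydrogenated.

- In favour: rings B and C, both fusion centres and the free tertiary alcohol arise together, with no protecting group. On late-stage step economy this plan is better.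
- Against: A3 is hard to reach. Ring D must carry its three contiguous centres without the help of ring C. The facial course of the ene step, the competition with chloride capture and the site of proton loss all depend on the macrocycle conformation. The final hydrogenation would set the ring B methyl centre on a flexible eight-membered ring.
- Comparison: the chosen plan sets that centre by a chair sigmatropic shift on a rigid cyclohexanone, which is easier to predict.

Alternative 3: Wagner–Meerwein contraction to ring D. The cut is the bond between the C/D fusion CH and the isopropyl-bearing carbon. Decalinol A5 (equatorial alcohol flanked by a gem-dimethyl carbon) would be ionised with Tf2O and 2,6-di-tert-butylpyridine to give isopropenyl hydrindanone A6, which on hydrogenation converges on 7.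

- In favour: the migration is stereospecific (antiperiplanar, inversion at the carbinol carbon), so the isopropyl centre and the trans fusion do not depend on a facial hydrogenation. On stereochemical certainty for ring D this plan is better than steps 2–4.
- Against: A5 needs its ring C carbonyl β to the fusion, which is not the substitution pattern of the Wieland–Miescher ketone, so several extra steps would be required. Methyl shift and simple elimination would compete. The route gains nothing for rings A and B.
- Comparison: equal from 7 onward; longer before it.

Key step: step 12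

Assumption (chemistry): the (R) enantiomer of the Hajos–Parrish ketone and the required enantiomer of 4-(trimethylsilyl)but-3-yn-2-ol are taken as purchasable; a centre-by-centre check of 17 and 22 against 28 shows full agreement, so the only design change is the use of a single enantiomer of the allene instead of the racemate; 12 is carried as a mixture of carbinol epimers, and the isopropyl centre drawn for 3, 4 and 5 is the expected one and is erased in step 3.

## Route

Indene numbering is used for the bicyclic compounds (C7a = quaternary methyl carbon, C5 = ring C carbonyl).

Step 1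
Reactants: 1 (R)-Hajos–Parrish ketone, (7aR)-7a-methyl-2,3,7,7a-tetrahydro-1H-indene-1,5(6H)-dione
Product: 2 (7aR)-7a-methyl-7,7a-dihydro-1H-indene-1,5(6H)-dione
Conditions: IBX (1.5 equiv), DMSO/PhF, 65 °C
Reagents that add atoms: none
Why: IBX dehydrogenation of ketones goes through the enol; the cyclopentanone enol and the dienol of the enone both lead to the same C2=C3 unsaturation, and the quaternary C7a blocks aromatisation.

Step 2
Reactants: 2 (7aR)-7a-methyl-7,7a-dihydro-1H-indene-1,5(6H)-dione
Product: 4 (3R,7aR)-7a-methyl-5-oxo-3-(propan-2-yl)-5,6,7,7a-tetrahydro-3H-inden-1-yl trifluoromethanesulfonate, via magnesium enolate 3 (not isolated)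
Conditions: iPrMgCl (1.2 equiv), CuBr·SMe2 (10 mol %), THF, −78 °C; then Comins' reagent, −78 → 0 °C
Reagents that add atoms: isopropylmagnesium chloride CC(C)[Mg]Cl; N-(5-chloropyridin-2-yl)bis(trifluoromethanesulfonimide) (Comins' reagent) O=S(=O)(N(c1ccc(Cl)cn1)S(=O)(=O)C(F)(F)F)C(F)(F)F
Why: Copper-catalysed 1,4-addition goes to the β-CH of the cyclopentenone (C3), since the other β-position (C3a) is fully substituted, and the magnesium enolate is O-sulfonylated (conjugate addition–enolate trapping). The isopropyl group should enter anti to the angular methyl, but this centre is erased in step 3.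

Step 3
Reactants: 4 enol triflate
Product: 6 (7aS)-7a-methyl-3-(propan-2-yl)-1,6,7,7a-tetrahydro-5H-inden-5-one, via skipped diene 5 (not isolated)
Conditions: Pd(OAc)2 (5 mol %), PPh3, HCO2H, nBu3N, DMF, 60 °C; then DBU, rt
Reagents that add atoms: none
Why: Palladium-catalysed formate reduction of the alkenyl triflate replaces OTf by H. The C3–H of 5 is doubly allylic and γ to the enone, so base moves the alkene into the fully conjugated linear dienone, which removes the C3 stereocentre and the ring D oxygen in one operation.

Step 4
Reactants: 6 linear dienone
Product: 7 (3R,3aS,7aR)-7a-methyl-3-(propan-2-yl)octahydro-5H-inden-5-one (trans-fused; isopropyl cis to the angular methyl)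
Conditions: H2 (4 atm), 10% Pd/C, EtOAc, rt
Reagents that add atoms: none
Why: Heterogeneous hydrogenation from the face opposite the angular methyl should saturate the γ,δ-alkene first and place the isopropyl group cis to the methyl. With both groups then on one face, the enone should be reduced from the other face, which puts the C3a hydrogen trans to the methyl.

Step 5
Reactants: 7 trans-hydrindanone
Product: 10 (3R,3aS,6R,7aR)-6-[(2S)-but-3-en-2-yl]-7a-methyl-3-(propan-2-yl)octahydro-5H-inden-5-one, via dicrotyl ketal 8 (not isolated), via crotyl enol ether 9 (not isolated)
Conditions: (E)-crotyl alcohol (8 equiv), TsOH·H2O (cat.), PhMe, Dean–Stark, 110 °C; then Et3N, concentrate; EtCO2H (cat.), o-xylene, 145 °C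
Reagents that add atoms: (E)-but-2-en-1-ol C/C=C/CO
Why: Ketalisation, loss of crotyl alcohol and Claisen rearrangement; trans-hydrindan-5-ones enolise away from the ring fusion (towards C6), and the allyl unit bonds anti to the syn-axial angular methyl, which gives the equatorial side chain directly. In the chair transition state the (E)-alkene places H rather than CH3 under the ring, which fixes the side-chain centre as (S).

Step 6
Reactants: 10 vinyl ketone
Product: 12 (3R,3aS,7aR)-6-[(2S)-hex-5-en-2-yl]-7a-methyl-3-(propan-2-yl)octahydro-1H-inden-5-ol (carbinol epimers), via alkylborane 11 (not isolated)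
Conditions: 9-BBN (2.5 equiv), THF, 0 °C → rt; then vinyl bromide (1 M in THF), Pd(dppf)Cl2 (5 mol %), aq. K3PO4, THF/DMF, 50 °C
Reagents that add atoms: vinyl bromide C=CBr
Why: 9-BBN hydroborates the terminal alkene at the CH2 terminus and also reduces the ketone, which is accepted; B-alkyl Suzuki–Miyaura coupling of the primary alkylborane with vinyl bromide adds the two missing carbons. No stereocentre of the chain or ring fusion is touched.

Step 7
Reactants: 12 alcohol (epimers)
Product: 13 (3R,3aS,6R,7aR)-6-[(2S)-hex-5-en-2-yl]-7a-methyl-3-(propan-2-yl)octahydro-5H-inden-5-one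
Conditions: Dess–Martin periodinane, NaHCO3, CH2Cl2, rt
Reagents that add atoms: none
Why: Dess–Martin oxidation of the secondary alcohol; the α-centre is already the favoured equatorial epimer, so the buffered conditions leave it unchanged.

Step 8
Reactants: 13 ketone
Product: 15 1-[5-hydroxy-6-[(2S)-hex-5-en-2-yl]-7a-methyl-3-(propan-2-yl)octahydro-1H-inden-5-yl]prop-2-en-1-one (hydroxyl axial and trans to the angular methyl; acryloyl equatorial), via lithium alkoxide 14 (not isolated)
Conditions: methoxyallene, nBuLi, THF, −78 °C; add 13, −78 °C; then 1 M HCl, THF, 0 °C
Reagents that add atoms: methoxyallene COC=C=C; water O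
Why: 1-Lithio-1-methoxyallene is an acryloyl anion equivalent; alkenyl-type organolithiums add to 2-substituted cyclohexanones from the equatorial direction, trans to the α-substituent, which gives the axial tertiary alcohol required. Mild acid hydrolyses the allenyl enol ether to the vinyl ketone.

Step 9
Reactants: 15 α-hydroxy enone
Product: 16 tert-butyldimethylsilyl ether of 15
Conditions: TBSOTf, 2,6-lutidine, CH2Cl2, −78 → 0 °C
Reagents that add atoms: tert-butyldimethylsilyl trifluoromethanesulfonate CC(C)(C)[Si](C)(C)OS(=O)(=O)C(F)(F)F
Why: Silylation of a tertiary alcohol with a silyl triflate and a hindered base. The ether keeps the alcohol from binding TiCl4 in step 12 and from being sulfonylated in step 15, and its bulk differentiates the enone faces.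

Step 10
Reactants: 16 diene
Product: 17 tricyclic cis-cyclooctenone silyl ether (rings B, C and D; trans B/C and C/D fusions; silyloxy group axial on ring C)
Conditions: second-generation Grubbs catalyst RuCl2(=CHPh)(H2IMes)(PCy3) (10 mol %), PhMe (1 mM), 80 °C
Reagents that add atoms: none
Why: Ring-closing metathesis; the catalyst loads on the terminal alkene and closes onto the vinyl ketone, and the eight-membered ring can only hold the cis alkene. The two chains are gauche on adjacent equatorial positions and the carbinol carbon is fully substituted, both of which favour closure.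

Step 11
Reactants: 18 4-(trimethylsilyl)but-3-yn-2-ol (single enantiomer)
Product: 21 1-(trimethylsilyl)buta-1,2-diene, via propargyl sulfonylhydrazine 19 (not isolated), via propargyl diazene 20 (not isolated)
Conditions: 2-O2NC6H4SO2NHNH2, PPh3, DEAD, THF, −15 °C → rt; pentane extraction, distillation
Reagents that add atoms: none
Why: Myers allene synthesis: Mitsunobu displacement with inversion, loss of sulfinic acid, then retro-ene loss of N2, which delivers hydrogen to the alkyne terminus on the face of the departing nitrogen. The stereocentre of 18 is thereby converted stereospecifically into the allene axis.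

Step 12
Reactants: 17 tricyclic cis-cyclooctenone silyl ether; 21 1-(trimethylsilyl)buta-1,2-diene of the handedness that delivers 22
Product: 22 tetracyclic ketone with ring A vinylsilane (A/B cis-fused; ring A methyl trans to the ring B CH2)
Conditions: TiCl4 (1.3 equiv), CH2Cl2, −78 °C; then 21 (2 equiv), −78 °C
Reagents that add atoms: none
Why: TiCl4 activates the enone carbonyl, and the allene attacks the β-carbon through its methyl-bearing terminus anti to silicon, giving a titanium enolate and a vinyl cation stabilised by the β C–Si bond; a 1,2-shift of silicon moves the cation to the former CH(Si) carbon, which the enolate α-carbon captures. The closest known reaction is the Danheiser (trimethylsilyl)cyclopentene annulation of cyclic enones with allenylsilanes. Ring A closes in a 5-endo mode (the enolate carbon attacks the cationic end of a C=C unit that ends up inside the ring), and because both bonds form on one face of the cis-enone the A/B fusion is cis at first. The A/B fusion CH is set by the enone face: the axial silyloxy group on the neighbouring carbon covers one face of the cyclooctenone, so addition should occur anti to it. The CH(CH3) centre is set by the reagent: attack anti to silicon on the chosen allene enantiomer places the methyl trans to the ring B CH2, which is also the less crowded arrangement in the ring-forming geometry, so reagent and substrate preferences should reinforce. The third new centre, the ketone α-carbon, follows from the suprafacial closure and is removed in step 15. The step needs terminus-to-β-carbon regiochemistry (secured by the β-silicon effect), ring closure in preference to loss of silicon to a propargyl ketone (favoured at −78 °C) and face selectivity (secured by the silyl ether on the rigid trans B/C frame).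

Step 13
Reactants: 22 vinylsilane
Product: 23 tetracyclic ketone with ring A cis-disubstituted alkene
Conditions: CF3CO2H, CH2Cl2, 0 °C → rt
Reagents that add atoms: none
Why: Protodesilylation of a vinylsilane: ipso protonation gives a β-silyl cation that loses silicon, so the alkene stays where it is and the CH(CH3) centre is not touched. The tertiary silyl ether should survive anhydrous acid at this temperature.

Step 14
Reactants: 23 ring A alkene
Product: 24 saturated tetracyclic ketone
Conditions: H2 (1 atm), 10% Pd/C, EtOAc, rt
Reagents that add atoms: none
Why: Hydrogenation of an unhindered disubstituted cyclopentene; no stereocentre is formed, and the ketone and silyl ether are inert.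

Step 15
Reactants: 24 saturated ketone
Product: 26 tetrasubstituted enol triflate (double bond towards ring A), via potassium enolate 25 (not isolated)
Conditions: KN(SiMe3)2 (1.5 equiv), THF, −78 °C; then PhNTf2, −78 → 0 °C
Reagents that add atoms: N-phenylbis(trifluoromethanesulfonimide) O=S(=O)(N(c1ccccc1)S(=O)(=O)C(F)(F)F)C(F)(F)F
Why: The ketone has a single α-hydrogen, on ring A, so enolisation is regiospecific and the enolate alkene can only be cis within the eight-membered ring; O-sulfonylation gives the enol triflate.

Step 16
Reactants: 26 enol triflate
Product: 27 tert-butyldimethylsilyl ether of the target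
Conditions: MeMgBr (3 equiv), Fe(acac)3 (10 mol %), THF/NMP, −20 → 0 °C
Reagents that add atoms: methylmagnesium bromide C[Mg]Br
Why: Iron-catalysed cross-coupling of alkenyl triflates with methyl Grignard reagent works on hindered, fully substituted triflates and keeps the alkene position; the silyl ether is inert.

Step 17
Reactants: 27 silyl ether
Product: 28 target
Conditions: Bu4NF, THF, 50 °C
Reagents that add atoms: none
Why: Fluoride cleavage of the silyl ether; the non-acidic conditions protect the tertiary allylic alcohol from ionisation.

## Compound list

1 | (R)-Hajos–Parrish ketone, (7aR)-7a-methyl-2,3,7,7a-tetrahydro-1H-indene-1,5(6H)-dione | C[C@@]12CCC(=O)C=C1CCC2=O | starting material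
2 | (7aR)-7a-methyl-7,7a-dihydro-1H-indene-1,5(6H)-dione | C[C@@]12CCC(=O)C=C1C=CC2=O | intermediate
3 | chloromagnesium C1-enolate of the 3-isopropyl adduct (isopropyl trans to methyl) | C[C@@]12CCC(=O)C=C1[C@H](C(C)C)C=C2O[Mg]Cl | intermediate
4 | (3R,7aR)-7a-methyl-5-oxo-3-(propan-2-yl)-5,6,7,7a-tetrahydro-3H-inden-1-yl trifluoromethanesulfonate | C[C@@]12CCC(=O)C=C1[C@H](C(C)C)C=C2OS(=O)(=O)C(F)(F)F | intermediate
5 | (3R,7aS)-7a-methyl-3-(propan-2-yl)-3,6,7,7a-tetrahydro-5H-inden-5-one (skipped diene) | C[C@@]12CCC(=O)C=C1[C@H](C(C)C)C=C2 | intermediate
6 | (7aS)-7a-methyl-3-(propan-2-yl)-1,6,7,7a-tetrahydro-5H-inden-5-one | C[C@@]12CCC(=O)C=C1C(C(C)C)=CC2 | intermediate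
7 | (3R,3aS,7aR)-7a-methyl-3-(propan-2-yl)octahydro-5H-inden-5-one | O=C1CC[C@@]2(C)CC[C@H](C(C)C)[C@@H]2C1 | intermediate
8 | 5,5-bis[(E)-but-2-enyloxy] ketal of 7 | C/C=C/COC1(OC/C=C/C)CC[C@@]2(C)CC[C@H](C(C)C)[C@@H]2C1 | intermediate
9 | (E)-but-2-enyl enol ether of 7 (C5=C6) | C/C=C/COC1=CC[C@@]2(C)CC[C@H](C(C)C)[C@@H]2C1 | intermediate
10 | (3R,3aS,6R,7aR)-6-[(2S)-but-3-en-2-yl]-7a-methyl-3-(propan-2-yl)octahydro-5H-inden-5-one | C=C[C@H](C)[C@H]1C[C@@]2(C)CC[C@H](C(C)C)[C@@H]2CC1=O | intermediate
11 | B-alkyl-9-BBN adduct of 10 with the carbonyl reduced to its 9-BBN borinate | C(C[C@H](C)[C@H]1C[C@@]2(C)CC[C@H](C(C)C)[C@@H]2CC1OB1C2CCCC1CCC2)B1C2CCCC1CCC2 | intermediate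
12 | 6-[(2S)-hex-5-en-2-yl]-7a-methyl-3-(propan-2-yl)octahydro-1H-inden-5-ol (carbinol epimers) | C=CCC[C@H](C)[C@H]1C[C@@]2(C)CC[C@H](C(C)C)[C@@H]2CC1O | intermediate
13 | (3R,3aS,6R,7aR)-6-[(2S)-hex-5-en-2-yl]-7a-methyl-3-(propan-2-yl)octahydro-5H-inden-5-one | C=CCC[C@H](C)[C@H]1C[C@@]2(C)CC[C@H](C(C)C)[C@@H]2CC1=O | intermediate
14 | lithium alkoxide of the 5-(1-methoxypropa-1,2-dienyl) carbinol | C=CCC[C@H](C)[C@H]1C[C@@]2(C)CC[C@H](C(C)C)[C@@H]2C[C@]1(O[Li])C(OC)=C=C | intermediate
15 | α-hydroxy vinyl ketone (axial OH, equatorial acryloyl) | C=CCC[C@H](C)[C@H]1C[C@@]2(C)CC[C@H](C(C)C)[C@@H]2C[C@]1(O)C(=O)C=C | intermediate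
16 | tert-butyldimethylsilyl ether of 15 | C=CCC[C@H](C)[C@H]1C[C@@]2(C)CC[C@H](C(C)C)[C@@H]2C[C@]1(O[Si](C)(C)C(C)(C)C)C(=O)C=C | intermediate
17 | tricyclic cis-cyclooctenone silyl ether (rings B, C, D) | O=C1/C=C\CC[C@H](C)[C@H]2C[C@@]3(C)CC[C@H](C(C)C)[C@@H]3C[C@]12O[Si](C)(C)C(C)(C)C | intermediate
18 | 4-(trimethylsilyl)but-3-yn-2-ol (single enantiomer; hand of 18–21 not drawn) | CC(O)C#C[Si](C)(C)C | starting material
19 | N-[4-(trimethylsilyl)but-3-yn-2-yl]-2-nitrobenzenesulfonohydrazide | CC(N(N)S(=O)(=O)c1ccccc1[N+](=O)[O-])C#C[Si](C)(C)C | intermediate
20 | [4-(trimethylsilyl)but-3-yn-2-yl]diazene | CC(N=N)C#C[Si](C)(C)C | intermediate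
21 | 1-(trimethylsilyl)buta-1,2-diene | [H]C(C)=C=C([H])[Si](C)(C)C | intermediate
22 | tetracyclic ketone with ring A vinylsilane | O=C1[C@@H]2C=C([Si](C)(C)C)[C@@H](C)[C@@H]2CC[C@H](C)[C@H]2C[C@@]3(C)CC[C@H](C(C)C)[C@@H]3C[C@]12O[Si](C)(C)C(C)(C)C | intermediate
23 | tetracyclic ketone with ring A alkene (silicon removed) | O=C1[C@@H]2C=C[C@@H](C)[C@@H]2CC[C@H](C)[C@H]2C[C@@]3(C)CC[C@H](C(C)C)[C@@H]3C[C@]12O[Si](C)(C)C(C)(C)C | intermediate
24 | saturated tetracyclic ketone | O=C1[C@@H]2CC[C@@H](C)[C@@H]2CC[C@H](C)[C@H]2C[C@@]3(C)CC[C@H](C(C)C)[C@@H]3C[C@]12O[Si](C)(C)C(C)(C)C | intermediate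
25 | potassium enolate of 24 | [K]O/C1=C2\CC[C@@H](C)[C@@H]2CC[C@H](C)[C@H]2C[C@@]3(C)CC[C@H](C(C)C)[C@@H]3C[C@]12O[Si](C)(C)C(C)(C)C | intermediate
26 | enol triflate of 24 | FC(F)(F)S(=O)(=O)O/C1=C2\CC[C@@H](C)[C@@H]2CC[C@H](C)[C@H]2C[C@@]3(C)CC[C@H](C(C)C)[C@@H]3C[C@]12O[Si](C)(C)C(C)(C)C | intermediate
27 | tert-butyldimethylsilyl ether of the target | C/C1=C2\CC[C@@H](C)[C@@H]2CC[C@H](C)[C@H]2C[C@@]3(C)CC[C@H](C(C)C)[C@@H]3C[C@]12O[Si](C)(C)C(C)(C)C | intermediate
28 | target | C/C1=C2\CC[C@@H](C)[C@@H]2CC[C@H](C)[C@H]2C[C@@]3(C)CC[C@H](C(C)C)[C@@H]3C[C@]12O | target

## Step count and least certain steps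

Total: 17 steps. Longest linear sequence: 16 steps (steps 1–10 and 12–17); step 11 is a one-step side branch.

**Step 12 (key step).** The most likely failure is loss of silicon from the vinyl cation before ring closure, which gives conjugate propargylation. The allene has no substituent on the silicon-bearing carbon, so the rearranged cation is poorly stabilised, and the twisted cis-cyclooctenone is only a moderate acceptor. Attack on the wrong enone face is the second risk.
Fallback, from 17 back to 23: enantiopure but-3-yn-2-ol would be converted with MsCl and Et3N into but-3-yn-2-yl methanesulfonate F1. Anti SN2' displacement with Bu3SnLi and CuBr·SMe2 would give tributyl(buta-1,2-dien-1-yl)stannane F2. With TiCl4 at −78 °C, F2 of the required handedness should add to 17 in an anti SE2' sense to give the β-(but-3-yn-2-yl) ketone F3 with the same methyl configuration. TBSOTf and Et3N would give the silyl enol ether F4, the only one possible. A 5-endo-dig carbocyclisation with (Ph3P)AuCl and AgBF4 in wet CH2Cl2 (Conia-ene type, monovalent gold) would close ring A and give 23 directly, without a protodesilylation step.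

**Step 4.** The most likely failure is poor facial selectivity at the ring-fusion carbon, because hydrindenones tend to take up hydrogen cis to the angular methyl unless a neighbouring group blocks that face.

**Step 2.** The most likely failure is incomplete O-sulfonylation of the hindered magnesium enolate next to the quaternary carbon (proton quench or C-sulfonylation); the copper-catalysed addition itself is routine.
Fallback, from 2 back to 6: the conjugate addition would be quenched with aqueous NH4Cl to give 3-isopropyl diketone F5. NaBH4 in EtOH at −20 °C should reduce only the saturated cyclopentanone carbonyl to hydroxy enone F6. MsCl and Et3N would give mesylate F7, and DBU in hot toluene would eliminate to 5 and isomerise it to 6.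

**Step 5.** The most likely failures are enol ether formation towards the ring-fusion side, a boat transition state, or acid-catalysed allylic transposition of the crotyl unit, each of which would erode regio- or stereocontrol.
Fallback, from 7 back to 10: LiN(iPr)2 and Me3SiCl at −78 °C would give the kinetic silyl enol ether F8 (C5=C6). Iridium-catalysed branch-selective allylation with (E)-crotyl methyl carbonate ([Ir(cod)Cl]2, a chiral phosphoramidite ligand chosen to give the (S) side-chain centre, CsF, ZnF2) would then set that centre under catalyst control and give 10.

**Step 10.** The most likely failure is oligomerisation by intermolecular metathesis, because the ring is medium-sized and the vinyl ketone is electron-poor and flanked by a fully substituted carbon.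
Fallback, from 16 back to 17: NaBH4 and CeCl3·7H2O in MeOH would reduce the vinyl ketone to the allylic alcohols F9. Ring-closing metathesis of this more reactive diene with RuCl2(=CHPh)(H2IMes)(PCy3) would give cyclooctenol F10, and Dess–Martin oxidation would give 17.

## Further compounds

F1 | step 12 | but-3-yn-2-yl methanesulfonate (single enantiomer; hand of F1 and F2 not drawn) | CC(OS(C)(=O)=O)C#C
F2 | step 12 | tributyl(buta-1,2-dien-1-yl)stannane | [H]C(C)=C=C([H])[Sn](CCCC)(CCCC)CCCC
F3 | step 12 | β-(but-3-yn-2-yl) cyclooctanone silyl ether (conjugate propargylation product of 17) | O=C1C[C@H]([C@H](C)C#C)CC[C@H](C)[C@H]2C[C@@]3(C)CC[C@H](C(C)C)[C@@H]3C[C@]12O[Si](C)(C)C(C)(C)C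
F4 | step 12 | tert-butyldimethylsilyl enol ether of F3 | CC(C)(C)[Si](C)(C)O/C1=C/[C@H]([C@H](C)C#C)CC[C@H](C)[C@H]2C[C@@]3(C)CC[C@H](C(C)C)[C@@H]3C[C@]12O[Si](C)(C)C(C)(C)C
F5 | step 2 | 7a-methyl-3-(propan-2-yl)-2,3,7,7a-tetrahydro-1H-indene-1,5(6H)-dione (isopropyl trans to methyl) | C[C@@]12CCC(=O)C=C1[C@H](C(C)C)CC2=O
F6 | step 2 | 1-hydroxy-7a-methyl-3-(propan-2-yl)-1,2,3,6,7,7a-hexahydro-5H-inden-5-one (hydroxyl cis to methyl) | C[C@@]12CCC(=O)C=C1[C@H](C(C)C)C[C@H]2O
F7 | step 2 | methanesulfonate of F6 | C[C@@]12CCC(=O)C=C1[C@H](C(C)C)C[C@H]2OS(C)(=O)=O
F8 | step 5 | trimethylsilyl enol ether of 7 (C5=C6) | C[Si](C)(C)OC1=CC[C@@]2(C)CC[C@H](C(C)C)[C@@H]2C1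
F9 | step 10 | allylic alcohols from 1,2-reduction of 16 (carbinol epimers) | C=CCC[C@H](C)[C@H]1C[C@@]2(C)CC[C@H](C(C)C)[C@@H]2C[C@]1(O[Si](C)(C)C(C)(C)C)C(O)C=C
F10 | step 10 | tricyclic cis-cyclooctenol silyl ether (carbinol epimers) | OC1/C=C\CC[C@H](C)[C@H]2C[C@@]3(C)CC[C@H](C(C)C)[C@@H]3C[C@]12O[Si](C)(C)C(C)(C)C
A1 | alternative 1 | 1,7-enyne on rings A and B (methallyl on the B/C fusion CH; 4-methylpent-2-ynyl on the carbinol carbon) | C/C1=C2\CC[C@@H](C)[C@@H]2CC[C@H](C)[C@@H](CC(C)=C)[C@]1(O)CC#CC(C)C
A2 | alternative 1 | tetracyclic ring D cyclopentenone | C/C1=C2\CC[C@@H](C)[C@@H]2CC[C@H](C)[C@H]2C[C@@]3(C)CC(=O)C(C(C)C)=C3C[C@]12O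
A3 | alternative 2 | twelve-membered enone carrying rings A and D | C/C1=C2\CC[C@@H](C)[C@@H]2CC/C(C)=C/C[C@@]2(C)CC[C@H](C(C)C)[C@@H]2CC1=O
A4 | alternative 2 | tetracyclic alcohol with exocyclic methylene on ring B | C/C1=C2\CC[C@@H](C)[C@@H]2CCC(=C)[C@H]2C[C@@]3(C)CC[C@H](C(C)C)[C@@H]3C[C@]12O
A5 | alternative 3 | trans-decalinol with equatorial hydroxyl next to the gem-dimethyl carbon | O=C1CC[C@@]2(C)CC[C@H](O)C(C)(C)[C@@H]2C1
A6 | alternative 3 | isopropenyl trans-hydrindanone | O=C1CC[C@@]2(C)CC[C@H](C(C)=C)[C@@H]2C1
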